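**Plan**

1. Ring atoms are called C1 (quaternary carbon with CH3 and CH2O), C2 (CH–CH3), C3, C4, C5 (isopropylidene carbon) and C6 (CH with the side chain). The retrosynthesis cuts the aryl ether C–O bond, the C–C bond between the first and second side-chain carbons, and, in one operation, the ring bonds C1–C2 and C5–C6.
2. The feature that allows this is the exocyclic tetrasubstituted C5=CMe2 next to the saturated C3–C4 unit: C2–C3–C4–C5=CMe2 is a vinylallene at a higher oxidation level, and C1/C6 with trans CH2O and chain carbons is an (E)-2-methylfumaraldehydic ester.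
3. Forward: the vinylallene (two steps) and the dienophile (two steps) are joined in the only ring-forming step, a [4+2] cycloaddition. Then follow Wittig chain extension, saturation of the two disubstituted alkenes, reduction, monosilylation, etherification with isofraxidin and desilylation.
4. All three stereocentres (C1, C2, C6) arise in the cycloaddition. Relative configuration comes from the (E)-dienophile and the (Z)-propenyl terminus through the endo-formyl transition state that the allene CMe2 group enforces; absolute configuration comes from a chiral oxazaborolidinium catalyst. No stereocentre is touched afterwards.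

Key step: step 5

**Step 1**
Reactants: 1 2-methylbut-3-yn-2-ol
Product: 3 2-methylbut-3-yn-2-yl methyl carbonate, via lithium 2-methylbut-3-yn-2-olate 2 (not isolated)
Conditions: n-BuLi (1.05 equiv), THF, −78 °C; then ClCO2Me, −78 → 0 °C
Reagents that add atoms: methyl chloroformate, COC(=O)Cl; n-butyllithium, [Li]CCCC (lithium of intermediate 2 only)
Why: Acylation of a tertiary lithium alkoxide with a chloroformate (carbonate formation) is routine and leaves the terminal alkyne untouched because only the more acidic O–H is deprotonated; no stereocentre.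

**Step 2**
Reactants: 3 2-methylbut-3-yn-2-yl methyl carbonate; 4 (Z)-prop-1-en-1-ylboronic acid
Product: 5 (5Z)-2-methylhepta-2,3,5-triene
Conditions: Pd(PPh3)4 (3 mol%), THF, rt → 40 °C, no added base; pentane extraction, product kept cold in solution
Reagents that add atoms: none
Why: Palladium-catalysed SN2'-type cross-coupling of a propargylic carbonate with an alkenylboronic acid (Suzuki–Miyaura-type): oxidative addition of zerovalent palladium with loss of CO2 gives an allenylpalladium methoxide that transmetallates without added base and reductively eliminates at the unsubstituted allene terminus with retention of the (Z)-alkene geometry, and no stereocentre arises because the CMe2 terminus makes the allene achiral.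

**Step 3**
Reactants: 6 2,2-dimethoxyacetaldehyde; 7 ethyl 2-(triphenyl-λ5-phosphanylidene)propanoate
Product: 8 ethyl (2E)-4,4-dimethoxy-2-methylbut-2-enoate
Conditions: CH2Cl2, rt
Reagents that add atoms: none
Why: Wittig olefination with an α-methyl stabilised ylide gives the (E)-trisubstituted enoate (ester trans to the acetal carbon), the geometry that later fixes the trans relation of the C1 and C6 substituents; no stereocentre.

**Step 4**
Reactants: 8 ethyl (2E)-4,4-dimethoxy-2-methylbut-2-enoate
Product: 9 ethyl (2E)-2-methyl-4-oxobut-2-enoate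
Conditions: TsOH·H2O (5 mol%), acetone/H2O, rt
Reagents that add atoms: water, O
Why: Acid-catalysed acetal hydrolysis releases the aldehyde under conditions too mild to isomerise the (E)-alkene or hydrolyse the ester; no stereocentre.

**Step 5**
Reactants: 5 (5Z)-2-methylhepta-2,3,5-triene; 9 ethyl (2E)-2-methyl-4-oxobut-2-enoate
Product: 10 ethyl (1R,2R,6R)-6-formyl-1,2-dimethyl-5-(propan-2-ylidene)cyclohex-3-ene-1-carboxylate
Conditions: (3aS)-1-(2-methylphenyl)-3,3-diphenyltetrahydro-1H,3H-pyrrolo[1,2-c][1,3,2]oxazaborole (20 mol%), (CF3SO2)2NH (18 mol%), CH2Cl2, −78 → −20 °C, diene and dienophile 1:1 (diene added as a cold solution); aqueous NaHCO3 quench at low temperature; adduct used promptly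
Reagents that add atoms: none
Why: Proposed new method: the formyl oxygen of 9 binds the cationic boron, which lowers the LUMO and places its largest coefficient on the ester-bearing carbon, and the s-cis vinylallene 5 adds in a concerted but asynchronous [4+2] cycloaddition through its propenyl and proximal allene π bonds while the orthogonal distal π bond is carried into the product as the isopropylidene; the closest known reaction types are the oxazaborolidinium-catalysed Diels–Alder reaction of enals with acyclic dienes and the thermal or Lewis acid-promoted Diels–Alder reaction of vinylallenes, and what has not been shown is a cis-substituted vinylallene as the diene under a chiral boron cation. The cyclohexene ring is closed intermolecularly in a suprafacial [π4s+π2s] mode, so both new σ bonds (C1–C2 and C5–C6) form on one face of each partner. Regiochemistry and endo geometry are secured by one substrate element: the CMe2 terminus puts a methyl group on each face of the allene carbon C5, so that only a dienophile carbon with hydrogen in its exo sector can bond there, which is the CH–CHO carbon with formyl endo and not the fully substituted carbon, and this matches the frontier-orbital pairing of the ester-bearing carbon with the propenyl terminus. The relative configuration follows from suprafacial addition: CO2Et and CHO stay trans (C1/C6) as in the (E)-dienophile, and the cis (inside) methyl of the (Z)-propenyl terminus ends cis to the exo CO2Et and trans to the endo CHO and C1 methyl (C2), an outcome that the trans-propenyl isomer could only reach through the sterically blocked exo-formyl arrangement; the cis methyl is tolerated in the s-cis conformer because the sp-hybridised allene terminus has no inside substituent. The absolute configuration is controlled by the catalyst, whose phenyl group is expected to cover the Si faces of both dienophile carbons so that the diene bonds to their Re faces. The selectivities needed are therefore regio-, endo- and enantiofacial selectivity plus chemoselectivity against the 1,5-hydrogen shift and acid-induced oligomerisation of 5, the last two being secured by the low temperature.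

**Step 6**
Reactants: 10 ethyl (1R,2R,6R)-6-formyl-1,2-dimethyl-5-(propan-2-ylidene)cyclohex-3-ene-1-carboxylate; 11 ethyl 2-(triphenyl-λ5-phosphanylidene)acetate
Product: 12 ethyl (1R,2R,6R)-6-[(1E)-3-ethoxy-3-oxoprop-1-en-1-yl]-1,2-dimethyl-5-(propan-2-ylidene)cyclohex-3-ene-1-carboxylate
Conditions: CH2Cl2, rt → 40 °C
Reagents that add atoms: none
Why: Wittig olefination with a stabilised, essentially non-basic ylide extends the aldehyde by two carbons to the (E)-enoate without epimerising C6 or moving the exocyclic alkene into conjugation; no new stereocentre.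

**Step 7**
Reactants: 12 ethyl (1R,2R,6R)-6-[(1E)-3-ethoxy-3-oxoprop-1-en-1-yl]-1,2-dimethyl-5-(propan-2-ylidene)cyclohex-3-ene-1-carboxylate
Product: 13 ethyl (1R,2R,6R)-2-(3-ethoxy-3-oxopropyl)-1,6-dimethyl-3-(propan-2-ylidene)cyclohexane-1-carboxylate
Conditions: 2-nitrobenzenesulfonohydrazide (excess, in portions), Et3N, CH2Cl2, rt
Reagents that add atoms: none
Why: Diimide reduction: HN=NH generated from the sulfonohydrazide transfers H2 in a concerted syn fashion to the two disubstituted alkenes (ring C3=C4 and the enoate) and does not touch the tetrasubstituted isopropylidene, and 1,4-addition or double-bond migration cannot occur by this mechanism; no new stereocentre.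

**Step 8**
Reactants: 13 ethyl (1R,2R,6R)-2-(3-ethoxy-3-oxopropyl)-1,6-dimethyl-3-(propan-2-ylidene)cyclohexane-1-carboxylate
Product: 14 3-[(1R,2R,3R)-2-(hydroxymethyl)-2,3-dimethyl-6-(propan-2-ylidene)cyclohexyl]propan-1-ol
Conditions: LiAlH4, THF, 0 °C → reflux; aqueous NaOH work-up
Reagents that add atoms: none
Why: Hydride reduction of both esters with LiAlH4 gives the diol, the hindered ester on the quaternary carbon included at reflux, and the isolated tetrasubstituted alkene and all stereocentres are inert.

**Step 9**
Reactants: 14 3-[(1R,2R,3R)-2-(hydroxymethyl)-2,3-dimethyl-6-(propan-2-ylidene)cyclohexyl]propan-1-ol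
Product: 15 [(1R,2R,6R)-2-{3-[(tert-butyldimethylsilyl)oxy]propyl}-1,6-dimethyl-3-(propan-2-ylidene)cyclohexyl]methanol
Conditions: TBSCl (1.05 equiv), imidazole, CH2Cl2, −20 → 0 °C
Reagents that add atoms: tert-butyldimethylsilyl chloride, CC(C)(C)[Si](C)(C)Cl
Why: Steric differentiation in silyl ether formation: the unhindered primary hydroxyl of the side chain is silylated much faster than the neopentyl hydroxyl on the quaternary carbon C1, which stays free for the next step.

**Step 10**
Reactants: 15 [(1R,2R,6R)-2-{3-[(tert-butyldimethylsilyl)oxy]propyl}-1,6-dimethyl-3-(propan-2-ylidene)cyclohexyl]methanol; 16 isofraxidin (7-hydroxy-6,8-dimethoxy-2H-chromen-2-one)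
Product: 17 7-{[(1R,2R,6R)-2-{3-[(tert-butyldimethylsilyl)oxy]propyl}-1,6-dimethyl-3-(propan-2-ylidene)cyclohexyl]methoxy}-6,8-dimethoxy-2H-chromen-2-one
Conditions: Bu3P=CHCN (cyanomethylenetributylphosphorane), toluene, 110 °C, sealed tube
Reagents that add atoms: none
Why: Mitsunobu-type etherification with a phosphorane reagent: the ylide deprotonates the acidic 7-hydroxycoumarin, the neopentyl alcohol is activated as an alkoxyphosphonium ion, and the phenoxide displaces Bu3P=O at the primary carbon at a temperature that a thermally stable phosphorane allows; the reacting carbon is not a stereocentre.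

**Step 11**
Reactants: 17 7-{[(1R,2R,6R)-2-{3-[(tert-butyldimethylsilyl)oxy]propyl}-1,6-dimethyl-3-(propan-2-ylidene)cyclohexyl]methoxy}-6,8-dimethoxy-2H-chromen-2-one
Product: 18 7-{[(1R,2R,6R)-2-(3-hydroxypropyl)-1,6-dimethyl-3-(propan-2-ylidene)cyclohexyl]methoxy}-6,8-dimethoxy-2H-chromen-2-one (target)
Conditions: HF·pyridine, THF/pyridine, 0 °C → rt
Reagents that add atoms: none
Why: Fluoride-induced cleavage of the primary silyl ether under buffered conditions leaves the coumarin lactone, the aryl ether and the tetrasubstituted alkene intact and gives the target.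

**Compound list**

1 | 2-methylbut-3-yn-2-ol | CC(C)(O)C#C | starting material
2 | lithium 2-methylbut-3-yn-2-olate | [Li+].[O-]C(C)(C)C#C | intermediate
3 | 2-methylbut-3-yn-2-yl methyl carbonate | COC(=O)OC(C)(C)C#C | intermediate
4 | (Z)-prop-1-en-1-ylboronic acid | C/C=C\B(O)O | starting material
5 | (5Z)-2-methylhepta-2,3,5-triene | CC(C)=C=C/C=C\C | intermediate
6 | 2,2-dimethoxyacetaldehyde | COC(OC)C=O | starting material
7 | ethyl 2-(triphenyl-λ5-phosphanylidene)propanoate | CCOC(=O)C(C)=P(c1ccccc1)(c1ccccc1)c1ccccc1 | starting material
8 | ethyl (2E)-4,4-dimethoxy-2-methylbut-2-enoate | CCOC(=O)/C(C)=C/C(OC)OC | intermediate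
9 | ethyl (2E)-2-methyl-4-oxobut-2-enoate | CCOC(=O)/C(C)=C/C=O | intermediate
10 | ethyl (1R,2R,6R)-6-formyl-1,2-dimethyl-5-(propan-2-ylidene)cyclohex-3-ene-1-carboxylate | CCOC(=O)[C@]1(C)[C@H](C)C=CC(=C(C)C)[C@H]1C=O | intermediate
11 | ethyl 2-(triphenyl-λ5-phosphanylidene)acetate | CCOC(=O)C=P(c1ccccc1)(c1ccccc1)c1ccccc1 | starting material
12 | ethyl (1R,2R,6R)-6-[(1E)-3-ethoxy-3-oxoprop-1-en-1-yl]-1,2-dimethyl-5-(propan-2-ylidene)cyclohex-3-ene-1-carboxylate | CCOC(=O)[C@]1(C)[C@H](C)C=CC(=C(C)C)[C@H]1/C=C/C(=O)OCC | intermediate
13 | ethyl (1R,2R,6R)-2-(3-ethoxy-3-oxopropyl)-1,6-dimethyl-3-(propan-2-ylidene)cyclohexane-1-carboxylate | CCOC(=O)[C@]1(C)[C@H](C)CCC(=C(C)C)[C@H]1CCC(=O)OCC | intermediate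
14 | 3-[(1R,2R,3R)-2-(hydroxymethyl)-2,3-dimethyl-6-(propan-2-ylidene)cyclohexyl]propan-1-ol | OC[C@]1(C)[C@H](C)CCC(=C(C)C)[C@H]1CCCO | intermediate
15 | [(1R,2R,6R)-2-{3-[(tert-butyldimethylsilyl)oxy]propyl}-1,6-dimethyl-3-(propan-2-ylidene)cyclohexyl]methanol | OC[C@]1(C)[C@H](C)CCC(=C(C)C)[C@H]1CCCO[Si](C)(C)C(C)(C)C | intermediate
16 | isofraxidin (7-hydroxy-6,8-dimethoxy-2H-chromen-2-one) | COc1cc2ccc(=O)oc2c(OC)c1O | starting material
17 | 7-{[(1R,2R,6R)-2-{3-[(tert-butyldimethylsilyl)oxy]propyl}-1,6-dimethyl-3-(propan-2-ylidene)cyclohexyl]methoxy}-6,8-dimethoxy-2H-chromen-2-one | COc1cc2ccc(=O)oc2c(OC)c1OC[C@]1(C)[C@H](C)CCC(=C(C)C)[C@H]1CCCO[Si](C)(C)C(C)(C)C | intermediate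
18 | 7-{[(1R,2R,6R)-2-(3-hydroxypropyl)-1,6-dimethyl-3-(propan-2-ylidene)cyclohexyl]methoxy}-6,8-dimethoxy-2H-chromen-2-one | COc1cc2ccc(=O)oc2c(OC)c1OC[C@]1(C)[C@H](C)CCC(=C(C)C)[C@H]1CCCO | target

**Step count**

Total: 11 steps. Longest linear sequence: 9 steps (steps 1, 2, 5–11, or steps 3–11).

**Steps most likely to fail**

Step 5 (Proposed new method). What may go wrong: ionisation of the acid-labile vinylallene by the cationic boron species (oligomerisation, or stepwise [2+2] addition through the distal allene π bond); slow turnover because both bond-forming pairs are hindered, so that the 1,5-hydrogen shift of the cis-vinylallene catches up on warming; or weak facial discrimination. If the sense of induction is opposite to the shielding model, the (3aR)-catalyst is used instead. The fallback uses known chemistry, sets out from 5 and 9 and returns at 10. The two are combined with the achiral Lewis acid Me2AlCl in CH2Cl2 at −78 °C (Lewis acid-promoted Diels–Alder reaction of a vinylallene), where the same substrate-based regio- and diastereocontrol should give racemic ethyl (1R*,2R*,6R*)-6-formyl-1,2-dimethyl-5-(propan-2-ylidene)cyclohex-3-ene-1-carboxylate F1. Condensation with (1R,2R)-N,N'-dimethyl-1,2-diphenylethane-1,2-diamine (Et2O, molecular sieves, rt) should convert the two enantiomers into the diastereomeric aminals ethyl (1R,2R,6R)-6-[(4R,5R)-1,3-dimethyl-4,5-diphenylimidazolidin-2-yl]-1,2-dimethyl-5-(propan-2-ylidene)cyclohex-3-ene-1-carboxylate F2 and ethyl (1S,2S,6S)-6-[(4R,5R)-1,3-dimethyl-4,5-diphenylimidazolidin-2-yl]-1,2-dimethyl-5-(propan-2-ylidene)cyclohex-3-ene-1-carboxylate F3, which are separated by chromatography. Mild hydrolysis of F2 (dilute aqueous HCl/Et2O, 0 °C) returns 10 as a single enantiomer.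

Step 10. What may go wrong: displacement at the neopentyl alkoxyphosphonium carbon by the doubly ortho-substituted phenoxide is slow, so that the reagent decomposes, the alcohol is returned, or ionisation with a 1,2-shift sets in. The fallback sets out from 15 and returns at 17. Alcohol 15 is converted with (CF3SO2)2O and 2,6-lutidine (CH2Cl2, −78 °C) into the isolated sulfonate [(1R,2R,6R)-2-{3-[(tert-butyldimethylsilyl)oxy]propyl}-1,6-dimethyl-3-(propan-2-ylidene)cyclohexyl]methyl trifluoromethanesulfonate F4. Separately, 16 is deprotonated with Cs2CO3 in DMF to caesium 6,8-dimethoxy-2-oxo-2H-chromen-7-olate F5, and F4 is added at 0 °C → rt. This replaces the redox condensation by SN2 displacement of a far better leaving group with a free phenoxide in a dipolar aprotic solvent.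

Step 7. What may go wrong: hydrogen transfer to the hindered ring alkene of the conjugated diene is incomplete because diimide disproportionates faster than it is consumed, which leaves the 3,4-ene after the enoate has been reduced. The fallback sets out from 12 and returns at 13. Hydrogenation with H2 (1 atm) and RhCl(PPh3)3 in benzene/ethanol at rt differentiates the alkenes by coordination to rhodium and migratory insertion instead of by a concerted group transfer; the tetrasubstituted alkene does not bind. No new compound is made (none F0).

**Further compounds**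

F1 | step 5 | racemic ethyl (1R*,2R*,6R*)-6-formyl-1,2-dimethyl-5-(propan-2-ylidene)cyclohex-3-ene-1-carboxylate | CCOC(=O)[C@]1(C)[C@H](C)C=CC(=C(C)C)[C@H]1C=O.CCOC(=O)[C@@]1(C)[C@@H](C)C=CC(=C(C)C)[C@@H]1C=O
F2 | step 5 | ethyl (1R,2R,6R)-6-[(4R,5R)-1,3-dimethyl-4,5-diphenylimidazolidin-2-yl]-1,2-dimethyl-5-(propan-2-ylidene)cyclohex-3-ene-1-carboxylate | CCOC(=O)[C@]1(C)[C@H](C)C=CC(=C(C)C)[C@H]1C1N(C)[C@H](c2ccccc2)[C@@H](c2ccccc2)N1C
F3 | step 5 | ethyl (1S,2S,6S)-6-[(4R,5R)-1,3-dimethyl-4,5-diphenylimidazolidin-2-yl]-1,2-dimethyl-5-(propan-2-ylidene)cyclohex-3-ene-1-carboxylate | CCOC(=O)[C@@]1(C)[C@@H](C)C=CC(=C(C)C)[C@@H]1C1N(C)[C@H](c2ccccc2)[C@@H](c2ccccc2)N1C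
F4 | step 10 | [(1R,2R,6R)-2-{3-[(tert-butyldimethylsilyl)oxy]propyl}-1,6-dimethyl-3-(propan-2-ylidene)cyclohexyl]methyl trifluoromethanesulfonate | FC(F)(F)S(=O)(=O)OC[C@]1(C)[C@H](C)CCC(=C(C)C)[C@H]1CCCO[Si](C)(C)C(C)(C)C
F5 | step 10 | caesium 6,8-dimethoxy-2-oxo-2H-chromen-7-olate | COc1cc2ccc(=O)oc2c(OC)c1[O-].[Cs+]
F0 | step 7 | none | none
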